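Watch the rate.

all flasks: gas 7.1 mM (held)
- north-west: starting material 0.10 M; second nucleophile 0.15 M; run made earlier
- south-west: starting material 0.050 M; second nucleophile 0.15 M; run made earlier
- theta: starting material 0.10 M (fed, over 3.0 d); second nucleophile 0.150 M; all else is in the flask from the start; the feed brings no volume worth counting; time 8.0 d
- delta: starting material 0.10 M (in portions, 2, over 3.0 d); second nucleophile 0.150 M; first portion at the start, last at 3.0 d; time 8.0 d
- epsilon: starting material 0.10 M; second nucleophile 0.150 M; everything together at the start; time 8.0 d
- beta: starting material 0.10 M; second nucleophile 0.150 M (fed, over 3.0 d); all else is in the flask from the start; the feed brings no volume worth counting; time 8.0 d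

- north-west (time / d: other capture product / %, target / %): 0.417: 12.2, 17.7; 0.833: 16.1, 18.9; 1.25: 17.5, 14.5; 2.50: 18.2, 3.3; 5.00: 18.6, 0
- south-west (time / h: other capture product / %, target / %): 4.00: 6.1, 7.7; 8.00: 10.2, 15.3; 12.0: 11.9, 16.2; 15.0: 13.2, 17.9; 20.0: 14.2, 17.4

(readings scatter by 0.5 percentage points)

* the flask that comes out highest in amount of other capture product, in percent of the starting material charged, or "all alike" when all lie within 1.5 percentage points (theta / delta / epsilon / beta / all alike)
* other capture product at the end, in percent of the starting material charged, theta
* other capture product at the end, in percent of the starting material charged, delta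
* other capture product at the end, in percent of the starting material charged, epsilon
* other capture product at the end, in percent of the starting material charged, beta

- the earlier runs were read with a standard deviation of 0.5 percentage points
- at the start none of the gas is in solution

- In the north-west run, the share of the charge held as other capture product grows at 0.293 d⁻¹ over the first interval, 0.0938 d⁻¹ over the next and 0.0336 d⁻¹ over the third, so each equal step slows it by 3.12, then 2.79.
- A roughly steady factor means roughly exponential decay: read from these scattered points, 0.366 d is the time in which the capture rate falls by a factor e, the capture time, an apparent first-order lifetime.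
- Summed over the steps, the end value is start rate times capture time, so the north-west plateau of 18.6% reads as a start rate of 0.509 d⁻¹.
- The south-west run, at half the charge, reads 0.287 d, so halving did not lengthen it.
- My bet is that this clock belongs to the flask, not to the portion. Epsilon then repeats the plateau. Delta's late portion earns hardly any, which leaves 9.30%. Theta, fed over 3.0 d, earns 2.27%. Beta holds no second nucleophile at the start, so I place it below epsilon, without a number.
- The forecast puts theta at 18.6%, delta at 18.6% and epsilon at 18.6%, on the ground that “Yield therefore depends only on nucleophile level, not on how starting material is added”; it puts beta at 47%, which makes beta its highest flask.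
- The flasks give epsilon highest: theta 5.72%, delta 9.70%, epsilon 18.4%, beta 9.22%.

    starting material ⇌ intermediate (K = 0.0510, k = 1.40 × 10⁻⁵ s⁻¹)
    first nucleophile + intermediate → target (k = 4.50 M⁻¹ s⁻¹)
    second nucleophile + intermediate → other capture product (k = 0.100 M⁻¹ s⁻¹)
    first nucleophile + target → over-reaction product (k = 0.00600 M⁻¹ s⁻¹)
    gas ⇌ first nucleophile, rate k5*(csat - [first nucleophile]) (kL = 4.00 × 10⁻⁴ s⁻¹)
    2 second nucleophile → self-condensation product (k = 1.70 × 10⁻⁴ M⁻¹ s⁻¹)

- In epsilon, half of the turnover of starting material to intermediate was done by 0.580 d, and c(second nucleophile) averaged 0.0272 M over the first 3.0 d. In theta at 3.00 d, second nucleophile stood at 5.91% of its charge and self-condensation product at 0.0681 M, with 27.1% of the starting material charged still standing as starting material. Theta exceeds my figure, and delta rose 1.5 percentage points after 3.00 d.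
- Take the neighbour of epsilon with c(second nucleophile) at 0.037 M, a quarter of the charge in epsilon: a proportional start rate and the same capture time give 4.59%. That neighbour gives 9.76%, twice as much, which at that start rate reads as a capture time of 0.778 d there.

All runs were generated by integration for substances that don't exist; noise was put on by code.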